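**Assumption:** the target SMILES has no stereocentre and no configurable double bond (achiral, drawn as one of several fast-interconverting enol tautomers), so there is no enantiomer to control; names follow the tautomer of the given SMILES.

## Retrosynthetic overview

- Target ⇒ its central-ring tri-O-methyl ether (last step: O-demethylation).
- Key disconnection: both ArCH2–C(filicinic ring) bonds, cut with reversed polarity. The filicinic ring carbon, normally the enol nucleophile, is used as an enolonium equivalent (phenyliodonium ylide of propionylfilicinic acid). It is joined to a carbon nucleophile (a bis-benzylic zinc reagent) in one Pd-catalysed double coupling.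
- Bis-zinc reagent ⇐ bis(chloromethyl)arene ⇐ 2,4,6-trimethoxybutyrophenone ⇐ 1,3,5-trimethoxybenzene + butanoyl chloride.
- Ylide ⇐ propionylfilicinic acid ⇐ flopropione (dearomative gem-dimethylation).
- Rings: none is built. All three come from commercial benzene rings; the two outer rings are dearomatised before the coupling, the central ring stays aromatic throughout.

## Route

Step 1
Reactants: 1 1,3,5-trimethoxybenzene; 2 butanoyl chloride
Product: 3 1-(2,4,6-trimethoxyphenyl)butan-1-one
Conditions: 2 (1.05 equiv), Bi(OTf)3 (5 mol %), MeNO2, 25 °C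
Reagents that add atoms: none
Why: Friedel–Crafts acylation of a very electron-rich arene stops cleanly after one acyl group because the ketone deactivates the ring.

Step 2
Reactants: 3 1-(2,4,6-trimethoxyphenyl)butan-1-one
Product: 4 1-[3,5-bis(chloromethyl)-2,4,6-trimethoxyphenyl]butan-1-one
Conditions: (CH2O)n (6 equiv), HCl (g), AcOH, 35 °C; used promptly
Reagents that add atoms: formaldehyde (as paraformaldehyde) C=O; hydrogen chloride Cl
Why: Blanc chloromethylation attacks the only two free ring positions, each flanked by two methoxy groups, and the fully substituted product cannot be alkylated further.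

Step 3
Reactants: 5 1-(2,4,6-trihydroxyphenyl)propan-1-one (flopropione)
Product: 6 3,5-dihydroxy-4,4-dimethyl-2-propanoylcyclohexa-2,5-dien-1-one (propionylfilicinic acid)
Conditions: MeI (2.2 equiv), NaOMe (3.5 equiv), MeOH, 0 → 25 °C; acidify, crystallise
Reagents that add atoms: iodomethane CI
Why: Known dearomative gem-dimethylation of an acylphloroglucinol: the phenoxide is C-methylated twice at one free ring carbon, the second methylation giving the stable enolised triketone (separated from mono- and 3,5-dimethyl by-products).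

Step 4
Reactants: 6 propionylfilicinic acid
Product: 7 5-hydroxy-6,6-dimethyl-3-oxo-2-(phenyliodonio)-4-propanoylcyclohexa-1,4-dien-1-olate (phenyliodonium ylide of 6)
Conditions: PhI(OAc)2 (1.05 equiv), CH2Cl2, 0 → 25 °C; precipitate with Et2O, store cold
Reagents that add atoms: (diacetoxyiodo)benzene CC(=O)OI(OC(C)=O)c1ccccc1
Why: Standard iodonium ylide formation by ligand exchange at iodine(III) with the only C–H acidic ring carbon of a cyclic β-diketone, which converts that nucleophilic carbon into an enolonium equivalent.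

Step 5
Reactants: 4 1-[3,5-bis(chloromethyl)-2,4,6-trimethoxyphenyl]butan-1-one; 7 phenyliodonium ylide of 6 (2.3 equiv)
Product: 10 1-{3,5-bis[(2,4-dihydroxy-3,3-dimethyl-6-oxo-5-propanoylcyclohexa-1,4-dien-1-yl)methyl]-2,4,6-trimethoxyphenyl}butan-1-one, via bis(benzylic zinc chloride) 8 (not isolated), via sodium enolate of the iodonium ylide 9 (not isolated)
Conditions: (i) 4, Zn dust (3 equiv), LiCl (3 equiv), THF, 0 → 25 °C; (ii) 7, NaH (2.3 equiv), THF/NMP, 0 °C; (iii) add (i) to (ii), Pd(OAc)2 (4 mol %), SPhos (8 mol %), 0 → 25 °C; aq. HCl work-up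
Reagents that add atoms: none
Why: Proposed new method: a Negishi-type double coupling in which Pd(0) inserts into the hypervalent C–I(III) bond of the ylide (PhI leaves) to give a C-bound Pd(II) enolate, the benzylic zinc transmetalates and reductive elimination forms each CH2–C bond, so the normally nucleophilic enol carbon is joined to a carbon nucleophile; the acidic enol of 7 is capped as its sodium salt first so it cannot protonate the zinc reagent, and the closest known reactions are the Pd-catalysed Suzuki-type coupling of phenyliodonium zwitterions of cyclic 1,3-dicarbonyls with boronic acids and the Negishi coupling of benzylic zinc chlorides with α-iodoenones.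

Step 6
Reactants: 10 tri-O-methyl ether
Product: 11 1-{3,5-bis[(2,4-dihydroxy-3,3-dimethyl-6-oxo-5-propanoylcyclohexa-1,4-dien-1-yl)methyl]-2,4,6-trihydroxyphenyl}butan-1-one (target)
Conditions: BBr3 (12 equiv), CH2Cl2, −78 → 0 °C; MeOH then H2O quench
Reagents that add atoms: none
Why: Lewis-acid cleavage of aryl methyl ethers (ketone-chelated ortho ethers first, then the hindered 4-OMe), with the intermediate O–B species making the ring electron-poorer and so less prone to acid cleavage of the methylene bridges.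

## Compound list

1 | 1,3,5-trimethoxybenzene | COc1cc(OC)cc(OC)c1 | starting material
2 | butanoyl chloride | CCCC(=O)Cl | starting material
3 | 1-(2,4,6-trimethoxyphenyl)butan-1-one | CCCC(=O)c1c(OC)cc(OC)cc1OC | intermediate
4 | 1-[3,5-bis(chloromethyl)-2,4,6-trimethoxyphenyl]butan-1-one | CCCC(=O)c1c(OC)c(CCl)c(OC)c(CCl)c1OC | intermediate
5 | 1-(2,4,6-trihydroxyphenyl)propan-1-one (flopropione) | CCC(=O)c1c(O)cc(O)cc1O | starting material
6 | 3,5-dihydroxy-4,4-dimethyl-2-propanoylcyclohexa-2,5-dien-1-one (propionylfilicinic acid) | CCC(=O)C1=C(O)C(C)(C)C(O)=CC1=O | intermediate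
7 | 5-hydroxy-6,6-dimethyl-3-oxo-2-(phenyliodonio)-4-propanoylcyclohexa-1,4-dien-1-olate (iodonium ylide of 6) | CCC(=O)C1=C(O)C(C)(C)C([O-])=C([I+]c2ccccc2)C1=O | intermediate
8 | [(5-butanoyl-2,4,6-trimethoxy-1,3-phenylene)bis(methylene)]bis(chlorozinc) | CCCC(=O)c1c(OC)c(C[Zn]Cl)c(OC)c(C[Zn]Cl)c1OC | intermediate (not isolated)
9 | sodium enolate of ylide 7 | CCC(=O)C1=C([O-])C(C)(C)C([O-])=C([I+]c2ccccc2)C1=O.[Na+] | intermediate (not isolated)
10 | 1-{3,5-bis[(2,4-dihydroxy-3,3-dimethyl-6-oxo-5-propanoylcyclohexa-1,4-dien-1-yl)methyl]-2,4,6-trimethoxyphenyl}butan-1-one | CCCC(=O)c1c(OC)c(CC2=C(O)C(C)(C)C(O)=C(C(=O)CC)C2=O)c(OC)c(CC2=C(O)C(C)(C)C(O)=C(C(=O)CC)C2=O)c1OC | intermediate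
11 | 1-{3,5-bis[(2,4-dihydroxy-3,3-dimethyl-6-oxo-5-propanoylcyclohexa-1,4-dien-1-yl)methyl]-2,4,6-trihydroxyphenyl}butan-1-one | CCCC(=O)c1c(O)c(CC2=C(O)C(C)(C)C(O)=C(C(=O)CC)C2=O)c(O)c(CC2=C(O)C(C)(C)C(O)=C(C(=O)CC)C2=O)c1O | target

## Step count and risks

Total steps: 6. Longest linear sequence: 4 (steps 1, 2, 5, 6; the branch 3, 4, 5, 6 is equally long).

**Most likely to fail, 1: step 5.** The coupling is new. The zinc reagent may be oxidised or protonated by the I(III) ylide, phenyl may transfer instead of the dione carbon, and both coupling sites are hindered.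
Fallback: sets out from 4 and returns at 10. The zinc reagent is replaced by an isolable boron nucleophile and the coupling is run as a Suzuki-type reaction in aqueous base, the manifold already known for such iodonium zwitterions, where the acidic enol of 7 needs no separate deprotonation. Miyaura borylation of 4 (B2pin2, Pd(dba)2, (4-MeOC6H4)3P, KOAc, toluene, 50 °C) gives 1-{2,4,6-trimethoxy-3,5-bis[(4,4,5,5-tetramethyl-1,3,2-dioxaborolan-2-yl)methyl]phenyl}butan-1-one F1. F1 is coupled with 7 (2.3 equiv; Pd(Pt-Bu3)2, LiOH, DME/H2O, 25 °C; acidify) to give 10.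

**Most likely to fail, 2: step 6.** BBr3/HBr may ionise the ArCH2–C bonds and cleave or scramble the methylene bridges.
Fallback: sets out from 3 and returns at 11. The protecting group is changed to benzyl so that the last step is a neutral hydrogenolysis. Ketone 3 is demethylated while no bridge is present (BBr3, CH2Cl2) to 1-(2,4,6-trihydroxyphenyl)butan-1-one F2. Benzylation (BnBr, K2CO3, DMF, 60 °C) gives 1-[2,4,6-tris(benzyloxy)phenyl]butan-1-one F3. Mild chloromethylation (MOMCl, cat. ZnCl2, CH2Cl2, 0 °C) gives 1-[2,4,6-tris(benzyloxy)-3,5-bis(chloromethyl)phenyl]butan-1-one F4. Zinc insertion as in step 5 gives the bis(benzylic zinc chloride) of the tribenzyl series F5, which is coupled with 9 under the step 5 conditions to 1-{2,4,6-tris(benzyloxy)-3,5-bis[(2,4-dihydroxy-3,3-dimethyl-6-oxo-5-propanoylcyclohexa-1,4-dien-1-yl)methyl]phenyl}butan-1-one F6. H2, Pd/C, EtOAc/MeOH, 25 °C then gives 11.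

**Most likely to fail, 3: step 2.** The very reactive benzylic chloride may alkylate unreacted arene to give diarylmethane oligomers, and 4 is solvolysis-prone.
Fallback: sets out from 3 and returns at 4. The CH2 units are introduced by cross-coupling instead of electrophilic substitution. NBS (2.1 equiv, MeCN, 0 °C) gives 1-(3,5-dibromo-2,4,6-trimethoxyphenyl)butan-1-one F7. Double Stille coupling with (tributylstannyl)methanol (Pd(Pt-Bu3)2, dioxane, 90 °C) gives 1-[3,5-bis(hydroxymethyl)-2,4,6-trimethoxyphenyl]butan-1-one F8. SOCl2 (CH2Cl2, 0 °C) converts F8 into 4.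

## Further compounds

F1 | step 5 | 1-{2,4,6-trimethoxy-3,5-bis[(4,4,5,5-tetramethyl-1,3,2-dioxaborolan-2-yl)methyl]phenyl}butan-1-one | CCCC(=O)c1c(OC)c(CB2OC(C)(C)C(C)(C)O2)c(OC)c(CB2OC(C)(C)C(C)(C)O2)c1OC
F2 | step 6 | 1-(2,4,6-trihydroxyphenyl)butan-1-one | CCCC(=O)c1c(O)cc(O)cc1O
F3 | step 6 | 1-[2,4,6-tris(benzyloxy)phenyl]butan-1-one | CCCC(=O)c1c(OCc2ccccc2)cc(OCc2ccccc2)cc1OCc1ccccc1
F4 | step 6 | 1-[2,4,6-tris(benzyloxy)-3,5-bis(chloromethyl)phenyl]butan-1-one | CCCC(=O)c1c(OCc2ccccc2)c(CCl)c(OCc2ccccc2)c(CCl)c1OCc1ccccc1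
F5 | step 6 | {[2,4,6-tris(benzyloxy)-5-butanoyl-1,3-phenylene]bis(methylene)}bis(chlorozinc) | CCCC(=O)c1c(OCc2ccccc2)c(C[Zn]Cl)c(OCc2ccccc2)c(C[Zn]Cl)c1OCc1ccccc1
F6 | step 6 | 1-{2,4,6-tris(benzyloxy)-3,5-bis[(2,4-dihydroxy-3,3-dimethyl-6-oxo-5-propanoylcyclohexa-1,4-dien-1-yl)methyl]phenyl}butan-1-one | CCCC(=O)c1c(OCc2ccccc2)c(CC2=C(O)C(C)(C)C(O)=C(C(=O)CC)C2=O)c(OCc2ccccc2)c(CC2=C(O)C(C)(C)C(O)=C(C(=O)CC)C2=O)c1OCc1ccccc1
F7 | step 2 | 1-(3,5-dibromo-2,4,6-trimethoxyphenyl)butan-1-one | CCCC(=O)c1c(OC)c(Br)c(OC)c(Br)c1OC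
F8 | step 2 | 1-[3,5-bis(hydroxymethyl)-2,4,6-trimethoxyphenyl]butan-1-one | CCCC(=O)c1c(OC)c(CO)c(OC)c(CO)c1OC
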